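The data stem from a simulated flask from invented constants; the scatter is artificial.

1. A pitfall with mirror-image substrates: the gap between them looks like the excess in the product. I test what that gap can carry.

| flask | left-handed substrate | right-handed substrate | partner | protic impurity | free catalyst | remark | time |
|---|---|---|---|---|---|---|---|
| violet | 0.070 M | 0.070 M | 0.15 M | 0.010 M | 65 µM | run made earlier |  |
| teal | 0.11 M | 0.11 M | 0.15 M | 0.010 M | 65 µM | run made earlier |  |
| flask | 0.050 M | 0.050 M | 0.150 M | 0.0100 M | 65 µM |  | 10 d |

- violet (time / d: left-handed substrate / %, right-handed substrate / %): 2.08: 45.5, 46.3; 4.00: 41.6, 43.7; 6.00: 39.7, 40.5; 8.00: 35.3, 38.0; 10.0: 34.8, 35.4; 12.0: 31.9, 33.8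
- teal (time / d: left-handed substrate / %, right-handed substrate / %): 2.08: 47.0, 46.9; 4.00: 44.8, 45.2; 6.00: 41.7, 43.7; 8.00: 40.1, 40.3; 10.0: 38.5, 38.5; 12.0: 37.4, 38.0

(each reading ± 0.5 percentage points)

* part of the left-handed substrate and right-handed substrate charged together that has reacted at 10 d
* excess of left-handed product over right-handed product in the product at 10 d
* excess of right-handed substrate over left-handed substrate among what is left of the two at 10 d

- free catalyst is single-handed; left-handed substrate and right-handed substrate are mirror images of each other, charged as a racemate, each of them at the stated concentration
- an excess is the difference of the two amounts in percent of their sum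
- an excess is below zero if the other one leads

2. Both runs hold the same single-handed catalyst. Yet the lead of right-handed over left-handed substrate, summed over the six readings and divided by the summed fractions reacted, is 6.67% in violet and 3.17% in teal, twice as much.

3. Each gap is a difference of two readings, so the teal share scatters by 1.8 percentage points. The two shares lie 3.5 points apart, less than twice that, so I pool them.

4. The gap share, the summed lead of both runs per summed fraction reacted, is 5.19%.

5. A straight line through the amounts reacted at 10.0 d, taken down to the flask's charge, gives me 37.3% reacted.

6. If each substrate stays in its own hand, the gap share equals the product excess, and the excess of right-handed substrate among what is left is the share times c/(1−c), with c the fraction reacted, here 3.08%. The runs hold no product reading to test that condition.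

7. The forecast says 36% reacted (30% to 43%), a product excess of 5% (2.5% to 9%) and a substrate excess of 2.8% (1.3% to 5.5%), with the words “The selectivity is small”. My fraction reacted and my substrate excess stand slightly higher.

The flask gives 37.5% reacted, a product excess of 10.2% and a substrate excess of 2.09%.

    free catalyst + left-handed substrate ⇌ catalyst intermediate A (K = 9.10 M⁻¹, k = 7500 M⁻¹ h⁻¹)
    free catalyst + right-handed substrate ⇌ catalyst intermediate B (K = 19.0 M⁻¹, k = 10000 M⁻¹ h⁻¹)
    partner + catalyst intermediate A → free catalyst + left-handed product (k = 66.0 M⁻¹ h⁻¹)
    partner + catalyst intermediate B → free catalyst + right-handed product (k = 25.0 M⁻¹ h⁻¹)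
    left-handed substrate ⇌ right-handed substrate (k = 0.00480 h⁻¹)
    partner + protic impurity → quenched reagent (k = 2.60 M⁻¹ h⁻¹)

In this flask, left-handed substrate crosses into right-handed substrate (racemisation) with a forward half-life of 6.0 d, that forward rate alone, shorter than the run. The product excess is twice the gap share 5.19%, and at the flask's fraction reacted the share gives 3.11% against the flask's substrate excess of 2.09%.

In the neighbour flask with 3.9 × 10⁻⁵ M free catalyst, the share at its 24.9% reacted gives 1.72%. Computed, that neighbour has a substrate excess of 1.27% and a product excess of 10.6%.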